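**Retrosynthetic overview**

1. 16 ⇐ 13 by Horner–Wadsworth–Emmons olefination at C13 and deprotection; 13 ⇐ allylsilane 12 by Hosomi–Sakurai addition to methyl vinyl ketone, which forms C9–C11 anti to the C10 methyl group and the C8=C17 methylene in the same event.
2. Ring A ⇐ ring B: formal (3+3) annulation of enone ester 4 with the bifunctional allylsilane 5. Conjugate allylation makes C1–C10, ester enolate alkylation makes C3–C4, and the temporary C2 methylidene is later cut down to the C2 oxygen.
3. Enabling feature: in 4 the ring-B unit C8(=O)–C9=C10 makes C10 an electrophilic β-carbon, while C4, the α-carbon of the ester hanging on C5, is a latent nucleophile. These 1,3-related sites of opposite polarity match the C1 (nucleophilic)–C2–C3 (electrophilic) unit of 5.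
4. 4 ⇐ (S)-2-methylcyclohex-2-enol by Johnson–Claisen rearrangement (sets C5) and allylic oxidation. Ring B is present from the start; ring A is formed second.

Key step: step 4

Remark: bicyclic compounds carry labdane numbering (ring A = C1–C5, C10; ring B = C5–C10; C17 = CH2 on C8; C18 = carboxyl on C4) and β is the face of the C10 methyl group; the target as drawn has 2β-OH, 4β-CH3, 4α-CO2H, 5α-H, 10β-CH3 and the C9 side chain α (trans to the C10 methyl group).
Remark: the propanoate α-carbon of 3, 4 and 6 (future C4) is carried as an inconsequential mixture of epimers and is left undefined in their SMILES, because it becomes planar in step 4.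

**Route**

Step 1
Reactants: 1 2-methylcyclohex-2-en-1-one
Product: 2 (1S)-2-methylcyclohex-2-en-1-ol
Conditions: (R)-1-methyl-3,3-diphenyl-tetrahydro-1H,3H-pyrrolo[1,2-c][1,3,2]oxazaborole ((R)-Me-CBS, 10 mol %), BH3·SMe2, THF, −20 °C; MeOH quench
Reagents that add atoms: none
Why: Corey–Bakshi–Shibata reduction, in which the catalyst tells the alkenyl flank (large) from the CH2 flank (small) of the ketone and, as the (R)-catalyst, should deliver hydride to give the (S)-carbinol.

Step 2
Reactants: 2 (1S)-2-methylcyclohex-2-en-1-ol
Product: 3 methyl 2-[(1S)-2-methylcyclohex-2-en-1-yl]propanoate (epimers at the propanoate α-carbon)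
Conditions: CH3CH2C(OMe)3 (5 equiv), EtCO2H (cat.), xylene, 140 °C, MeOH distilled off
Reagents that add atoms: trimethyl orthopropionate CCC(OC)(OC)OC
Why: Johnson–Claisen rearrangement, in which the ketene acetal formed on oxygen rearranges suprafacially ([3,3]), so the new C–C bond at the ring carbon (future C5) forms on the face that carried the C–O bond and the double bond moves to the methyl-bearing position.

Step 3
Reactants: 3 methyl 2-[(1S)-2-methylcyclohex-2-en-1-yl]propanoate
Product: 4 methyl 2-[(1S)-2-methyl-4-oxocyclohex-2-en-1-yl]propanoate (epimers at the propanoate α-carbon)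
Conditions: Rh2(cap)4 (dirhodium tetracaprolactamate, 1 mol %), t-BuOOH (5 equiv), K2CO3 (cat.), CH2Cl2, rt
Reagents that add atoms: tert-butyl hydroperoxide CC(C)(C)OO
Why: allylic oxidation by a tert-butylperoxyl radical chain, in which hydrogen abstraction at the ring CH2 next to the CH end of the trisubstituted alkene and oxygenation at that carbon should give the 3-methyl enone without touching the stereocentre.

Step 4
Reactants: 4 methyl 2-[(1S)-2-methyl-4-oxocyclohex-2-en-1-yl]propanoate; 5 [2-(chloromethyl)prop-2-en-1-yl]trimethylsilane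
Product: 7 trans-fused bicyclic silyl enol ether (4α-CO2Me/4β-CH3/10β-CH3/5α-H; 2-methylidene; C8(OSiMe3)=C9), via monocyclic silyl enol ether allyl chloride 6 (not isolated)
Conditions: 5 (1.5 equiv), (CF3SO2)2NH (5 mol %), toluene, −78 → −30 °C; then THF, LiN(iPr)2 (1.2 equiv), −78 → −20 °C
Reagents that add atoms: none
Why: Me3SiN(SO2CF3)2, formed in the flask from the imide and 5, silylates the enone oxygen, the allylsilane terminus (future C1) attacks the β-carbon (future C10) and the silyl group is handed on to the enolate oxygen (Hosomi–Sakurai conjugate allylation in its silyl-transfer form), so 6 carries a masked ring-B enolate; LiN(iPr)2 then forms the ester enolate, whose α-carbon (future C4) displaces the allylic chloride (future C3) in an intramolecular SN2 alkylation. The closest known reaction types are methylenecycloalkane annulations with this bifunctional allylsilane (Lewis acid allylation, then base-mediated C-alkylation) and alkylative ring closures of ester enolates. Ring A closes in the 6-exo-tet (enolexo) mode through a chair transition state. C10 is controlled by the C5 substituent, which sits pseudoaxial to avoid A(1,2) strain with the C10 methyl group and sends the allyl group to the opposite face, which after closure is the trans ring fusion with the methyl group axial; C4 is controlled by A(1,3) strain in the tetrasubstituted enolate (C5–H eclipses the enolate plane), which places the ester carbon equatorial (α) and the methyl group axial (β). The step needs C-alkylation at C4 and not five-membered closure at C9 by the ring-B enolate, and this is secured because that enolate is locked as its silyl ether while the ester α-hydrogen is the only acidic site left for the amide base.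

Step 5
Reactants: 7 trans-fused bicyclic silyl enol ether
Product: 8 bicyclic enol triflate (4α-CO2Me/4β-CH3/10β-CH3/5α-H; 2-methylidene; C8(OSO2CF3)=C9)
Conditions: CsF, PhN(SO2CF3)2, MeOCH2CH2OMe, rt
Reagents that add atoms: N-phenylbis(trifluoromethanesulfonimide) O=S(=O)(N(c1ccccc1)S(=O)(=O)C(F)(F)F)C(F)(F)F
Why: fluoride cleaves the O–Si bond and the enolate is triflated as it forms (silyl enol ether to enol triflate exchange), so the C8=C9 regiochemistry written in by the conjugate addition should be kept.

Step 6
Reactants: 8 bicyclic enol triflate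
Product: 9 2-oxo enol triflate (C2=O; otherwise as 8)
Conditions: OsO4 (2 mol %), NaIO4 (4 equiv), 2,6-lutidine, dioxane/H2O, rt
Reagents that add atoms: osmium tetroxide (catalytic oxygen carrier) O=[Os](=O)(=O)=O; sodium periodate [Na+].[O-]I(=O)(=O)=O
Why: Lemieux–Johnson cleavage, in which OsO4 dihydroxylates the electron-rich 1,1-disubstituted alkene and NaIO4 cleaves the diol, while the electron-poor enol triflate should not be attacked.

Step 7
Reactants: 9 2-oxo enol triflate
Product: 10 2β-hydroxy enol triflate
Conditions: NaBH4, MeOH/THF, −20 → 0 °C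
Reagents that add atoms: none
Why: substrate-controlled ketone reduction, in which the β face of the C2 carbonyl is shielded by the two syn-axial methyl groups on C4 and C10, so hydride should enter from the α face and give the axial 2β-alcohol, while ester and enol triflate stay inert to NaBH4.

Step 8
Reactants: 10 2β-hydroxy enol triflate
Product: 11 2β-(tert-butyldimethylsilyloxy) enol triflate
Conditions: t-BuMe2SiOSO2CF3, 2,6-lutidine, CH2Cl2, 0 °C → rt
Reagents that add atoms: tert-butyldimethylsilyl trifluoromethanesulfonate CC(C)(C)[Si](C)(C)OS(=O)(=O)C(F)(F)F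
Why: silylation by a silyl triflate and a hindered pyridine base, which is the standard way to cap a hindered axial secondary alcohol and keeps protic acid out of the Lewis acid step 10.

Step 9
Reactants: 11 2β-(tert-butyldimethylsilyloxy) enol triflate
Product: 12 allylsilane (2β-OSiMe2t-Bu; C8(CH2SiMe3)=C9; otherwise as 11)
Conditions: Me3SiCH2MgCl (2 equiv), Pd(PPh3)4 (5 mol %), THF, rt
Reagents that add atoms: (trimethylsilyl)methylmagnesium chloride C[Si](C)(C)C[Mg]Cl
Why: Kumada cross-coupling of an enol triflate under zerovalent palladium catalysis, which should give the allylsilane with the double bond fixed at C8=C9, the hindered ester on the quaternary C4 being slow to add this Grignard reagent.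

Step 10
Reactants: 12 allylsilane
Product: 13 methyl ketone (2β-OSiMe2t-Bu; C8=CH2; 9α-(3-oxobutyl)/9β-H; 4α-CO2Me)
Conditions: CH2=CHCOCH3 (2 equiv), TiCl4 (1.2 equiv), CH2Cl2, −78 °C; aq. NaHCO3
Reagents that add atoms: methyl vinyl ketone CC(=O)C=C
Why: Hosomi–Sakurai conjugate addition (SE2′), in which the γ-carbon C9 attacks the activated enone from the α face, anti to the axial C10 methyl group on the neighbouring carbon, so the side chain is set α, and loss of silicon places the double bond at C8=C17; the new centre is not α to a carbonyl group and cannot epimerise.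

Step 11
Reactants: 13 methyl ketone
Product: 14 silyl-protected diester (13E ethyl enoate on the 9α chain; 4α-CO2Me; 2β-OSiMe2t-Bu; C8=CH2)
Conditions: (EtO)2P(O)CH2CO2Et, NaH, THF, 0 → 60 °C
Reagents that add atoms: triethyl phosphonoacetate CCOC(=O)CP(=O)(OCC)OCC
Why: Horner–Wadsworth–Emmons olefination of the only ketone, in which the stabilised phosphonate should favour the E isomer (ester trans to the larger CH2 branch), the minor Z isomer being removed by chromatography.

Step 12
Reactants: 14 silyl-protected diester
Product: 15 hydroxy diester (2β-OH; 4α-CO2Me; 13E ethyl enoate; C8=CH2)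
Conditions: HF·pyridine, pyridine, THF, 0 °C → rt
Reagents that add atoms: none
Why: fluoride-mediated cleavage of the silyl ether under buffered conditions that should leave the exocyclic alkene and both esters untouched.

Step 13
Reactants: 15 hydroxy diester
Product: 16 (2S,4R,5R,9R,10R,13E)-2-hydroxylabda-8(17),13-diene-15,18-dioic acid (target)
Conditions: KOH, EtOH/H2O, 80 °C; then aq. HCl to pH 2
Reagents that add atoms: potassium hydroxide [K+].[OH-]
Why: saponification, in which the unsaturated ethyl ester hydrolyses readily and the equatorial methyl ester on the quaternary C4 under the more forcing conditions, with no epimerisable stereocentre next to either carboxyl group.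

**Compound list**

1 | 2-methylcyclohex-2-en-1-one | CC1=CCCCC1=O | starting material
2 | (1S)-2-methylcyclohex-2-en-1-ol | O[C@H]1CCCC=C1C | intermediate
3 | methyl 2-[(1S)-2-methylcyclohex-2-en-1-yl]propanoate | COC(=O)C(C)[C@@H]1CCCC=C1C | intermediate
4 | methyl 2-[(1S)-2-methyl-4-oxocyclohex-2-en-1-yl]propanoate | COC(=O)C(C)[C@@H]1CCC(=O)C=C1C | intermediate
5 | [2-(chloromethyl)prop-2-en-1-yl]trimethylsilane | C=C(CCl)C[Si](C)(C)C | starting material
6 | methyl 2-[(1S,2S)-2-[2-(chloromethyl)prop-2-en-1-yl]-2-methyl-4-(trimethylsilyloxy)cyclohex-3-en-1-yl]propanoate | COC(=O)C(C)[C@@H]1CCC(O[Si](C)(C)C)=C[C@@]1(C)CC(=C)CCl | intermediate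
7 | trans-fused bicyclic silyl enol ether (4α-CO2Me, 4β-CH3, 10β-CH3, 5α-H, 2-methylidene, C8(OSiMe3)=C9) | COC(=O)[C@]1(C)CC(=C)C[C@]2(C)C=C(O[Si](C)(C)C)CC[C@@H]12 | intermediate
8 | bicyclic enol triflate (as 7 with C8(OSO2CF3)=C9) | COC(=O)[C@]1(C)CC(=C)C[C@]2(C)C=C(OS(=O)(=O)C(F)(F)F)CC[C@@H]12 | intermediate
9 | 2-oxo enol triflate | COC(=O)[C@]1(C)CC(=O)C[C@]2(C)C=C(OS(=O)(=O)C(F)(F)F)CC[C@@H]12 | intermediate
10 | 2β-hydroxy enol triflate | COC(=O)[C@]1(C)C[C@@H](O)C[C@]2(C)C=C(OS(=O)(=O)C(F)(F)F)CC[C@@H]12 | intermediate
11 | 2β-(tert-butyldimethylsilyloxy) enol triflate | COC(=O)[C@]1(C)C[C@@H](O[Si](C)(C)C(C)(C)C)C[C@]2(C)C=C(OS(=O)(=O)C(F)(F)F)CC[C@@H]12 | intermediate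
12 | allylsilane (2β-OSiMe2t-Bu, C8(CH2SiMe3)=C9) | COC(=O)[C@]1(C)C[C@@H](O[Si](C)(C)C(C)(C)C)C[C@]2(C)C=C(C[Si](C)(C)C)CC[C@@H]12 | intermediate
13 | methyl ketone (2β-OSiMe2t-Bu, C8=CH2, 9α-(3-oxobutyl), 9β-H) | COC(=O)[C@]1(C)C[C@@H](O[Si](C)(C)C(C)(C)C)C[C@]2(C)[C@H](CCC(C)=O)C(=C)CC[C@@H]12 | intermediate
14 | silyl-protected diester (13E ethyl enoate, 4α-CO2Me, 2β-OSiMe2t-Bu) | COC(=O)[C@]1(C)C[C@@H](O[Si](C)(C)C(C)(C)C)C[C@]2(C)[C@H](CC/C(C)=C/C(=O)OCC)C(=C)CC[C@@H]12 | intermediate
15 | hydroxy diester (2β-OH, 4α-CO2Me, 13E ethyl enoate) | COC(=O)[C@]1(C)C[C@@H](O)C[C@]2(C)[C@H](CC/C(C)=C/C(=O)OCC)C(=C)CC[C@@H]12 | intermediate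
16 | (2S,4R,5R,9R,10R,13E)-2-hydroxylabda-8(17),13-diene-15,18-dioic acid | C=C1CC[C@@H]2[C@](C)(C[C@H](O)C[C@@]2(C)C(=O)O)[C@@H]1CC/C(C)=C/C(=O)O | target

**Step count and risks**

Total step count: 13. Longest linear sequence: 13 steps (1 to 16; 5 enters at step 4).

Steps most likely to fail:

1. Step 4. The trimethylsilyl group may migrate from the ring-B enol ether to the ester enolate, after which the freed ring-B enolate would close a five-membered ring at C9; the silyl-transfer allylation of the hindered β-carbon may also stall. The fallback sets out from 6, made as in the first stage, and locks the ring-B enolate in a form that cannot migrate before any base is added. CsF and PhN(SO2CF3)2 convert crude 6 into the monocyclic enol triflate F1, and LiN(iPr)2 in THF at −78 °C then closes ring A by the same ester enolate alkylation. This gives 8 directly, so the route is rejoined at 8 and step 5 is not needed.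

2. Step 10. Protodesilylation of the allylsilane by adventitious acid, or slow attack at the neopentyl-type C9, may give the exocyclic alkene without the side chain. The fallback sets out from 7 and builds the side chain through ring-B enolate chemistry instead. Mukaiyama–Michael addition of 7 to methyl vinyl ketone (TiCl4, CH2Cl2, −78 °C; axial attack anti to the C10 methyl group) gives the diketone F2. Horner–Wadsworth–Emmons olefination of its methyl ketone gives the keto enoate F3. Lemieux–Johnson cleavage of the C2 methylidene gives the 2,8-diketone F4, and NaBH4 at low temperature reduces the less hindered C2 carbonyl from the α face to the 2β-hydroxy 8-ketone F5. Non-basic methylenation (Zn, CH2Br2, TiCl4), chosen so that C9 is not epimerised, then gives 15, where the route is rejoined.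

3. Step 3. Hydrogen abstraction at the tertiary allylic C–H of the stereocentre would erode its configuration and give the transposed enone, and over-oxidation may occur. The fallback sets out from 1 and carries the C8 oxygen from the start. Mn(OAc)3 in hot benzene acetoxylates the α′-position to give 6-acetoxy-2-methylcyclohex-2-en-1-one F6. Reduction as in step 1 gives the acetoxy allylic alcohol F7 (carbinol centre in the same spatial sense as 2, mixture at the acetoxy carbon). Johnson–Claisen rearrangement as in step 2 gives methyl 2-[(1S)-4-acetoxy-2-methylcyclohex-2-en-1-yl]propanoate F8. K2CO3 in MeOH frees the allylic alcohol F9, and MnO2 oxidises it to 4, where the route is rejoined.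

Further compounds

F1 | step 4 | monocyclic enol triflate (triflate analogue of 6) | COC(=O)C(C)[C@@H]1CCC(OS(=O)(=O)C(F)(F)F)=C[C@@]1(C)CC(=C)CCl
F2 | step 10 | diketone (2-methylidene, C8=O, 9α-(3-oxobutyl), 4α-CO2Me) | COC(=O)[C@]1(C)CC(=C)C[C@]2(C)[C@H](CCC(C)=O)C(=O)CC[C@@H]12
F3 | step 10 | keto enoate (2-methylidene, C8=O, 13E ethyl enoate) | COC(=O)[C@]1(C)CC(=C)C[C@]2(C)[C@H](CC/C(C)=C/C(=O)OCC)C(=O)CC[C@@H]12
F4 | step 10 | 2,8-diketone (13E ethyl enoate) | COC(=O)[C@]1(C)CC(=O)C[C@]2(C)[C@H](CC/C(C)=C/C(=O)OCC)C(=O)CC[C@@H]12
F5 | step 10 | 2β-hydroxy 8-ketone (13E ethyl enoate) | COC(=O)[C@]1(C)C[C@@H](O)C[C@]2(C)[C@H](CC/C(C)=C/C(=O)OCC)C(=O)CC[C@@H]12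
F6 | step 3 | 6-acetoxy-2-methylcyclohex-2-en-1-one | CC(=O)OC1CCC=C(C)C1=O
F7 | step 3 | 6-acetoxy-2-methylcyclohex-2-en-1-ol (carbinol centre as in 2) | O[C@H]1C(OC(C)=O)CCC=C1C
F8 | step 3 | methyl 2-[(1S)-4-acetoxy-2-methylcyclohex-2-en-1-yl]propanoate | COC(=O)C(C)[C@@H]1CCC(OC(C)=O)C=C1C
F9 | step 3 | methyl 2-[(1S)-4-hydroxy-2-methylcyclohex-2-en-1-yl]propanoate | COC(=O)C(C)[C@@H]1CCC(O)C=C1C
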